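**Retrosynthetic overview**

- Gardenin E is reached by hydrogenolysis of its 3',5'-dibenzyl ether.
- The strategy rests on ring A: C5–OH and C8–OMe are para, with C6–OMe and C7–OMe between them. Carbons C5–C8 and their four oxygens are therefore a dimethyl squarate unit annulated across the C4a=C8a bond of a 2-aryl-4-pyranone (ring C). The C4a–C5 bond is formed by thermal ring expansion of a 4-methoxy-4-(4-pyranon-6-yl)cyclobutenone.
- The cyclobutenone comes from O-methylation of the carbinol formed by 1,2-addition of the C6-magnesiated 2-aryl-4-pyranone to dimethyl squarate.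
- The 2-aryl-4-pyranone comes from enolate acylation/cyclization of (E)-4-methoxybut-3-en-2-one with 3,5-bis(benzyloxy)-4-methoxybenzoyl chloride, made from methyl 3,5-dihydroxy-4-methoxybenzoate.
- Ring order: ring B (purchased), ring C (pyranone), temporary four-membered ring, ring A.

Key step: step 7

Remark: the quaternary carbon of the cyclobutenone in the two squarate-derived intermediates is a stereocentre. It is formed racemic and is erased in the key step, so both compounds are drawn without configuration. Pyranone locants of the 2-aryl-4H-pyran-4-one are kept in the names of later compounds.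

**Step 1**
Reactants: 1 methyl 3,5-dihydroxy-4-methoxybenzoate
Product: 2 methyl 3,5-bis(benzyloxy)-4-methoxybenzoate
Conditions: BnBr (2.4 equiv), K2CO3, DMF, 60 °C
Reagents that add atoms: benzyl bromide, BrCc1ccccc1
Why: Williamson etherification, in which both phenoxides formed with K2CO3 are benzylated by SN2 while the ester and the methyl ether are inert.

**Step 2**
Reactants: 2 methyl 3,5-bis(benzyloxy)-4-methoxybenzoate
Product: 3 3,5-bis(benzyloxy)-4-methoxybenzoic acid
Conditions: LiOH, THF/MeOH/H2O, 50 °C; then 1 M HCl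
Reagents that add atoms: lithium hydroxide, [Li+].[OH-]
Why: Ester saponification by acyl substitution with hydroxide leaves aryl benzyl and methyl ethers untouched, and acidification releases the acid.

**Step 3**
Reactants: 3 3,5-bis(benzyloxy)-4-methoxybenzoic acid
Product: 4 3,5-bis(benzyloxy)-4-methoxybenzoyl chloride
Conditions: (COCl)2, DMF (cat.), CH2Cl2, 0 °C to rt; used crude
Reagents that add atoms: oxalyl chloride, ClC(=O)C(=O)Cl
Why: Vilsmeier-type activation of the acid by oxalyl chloride and catalytic DMF gives the acyl chloride under cold, non-Lewis-acidic conditions that spare the benzyl ethers.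

**Step 4**
Reactants: 4 3,5-bis(benzyloxy)-4-methoxybenzoyl chloride; 5 (E)-4-methoxybut-3-en-2-one
Product: 8 2-[3,5-bis(benzyloxy)-4-methoxyphenyl]-4H-pyran-4-one, via lithium dienolate 6 (not isolated), via enol ether diketone 7 (not isolated)
Conditions: 5 (2.2 equiv), LiN(SiMe3)2 (2.2 equiv), THF, −78 °C; add 4; CF3CO2H quench, then CF3CO2H (cat.), toluene, rt
Reagents that add atoms: none
Why: Claisen-type C-acylation of the kinetic methyl-ketone enolate by the aroyl chloride gives the β-diketone (the second equivalent of enolate absorbs its acidity), whose enol oxygen then adds to the β-methoxy enone and expels methanol under acid, the established acylation–cyclization route to 2-substituted 4-pyranones.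

**Step 5**
Reactants: 8 2-[3,5-bis(benzyloxy)-4-methoxyphenyl]-4H-pyran-4-one; 9 dimethyl squarate (3,4-dimethoxycyclobut-3-ene-1,2-dione)
Product: 11 racemic 4-{2-[3,5-bis(benzyloxy)-4-methoxyphenyl]-4-oxo-4H-pyran-6-yl}-4-hydroxy-2,3-dimethoxycyclobut-2-en-1-one, via pyranon-6-ylmagnesium chloride 10 (not isolated)
Conditions: TMPMgCl·LiCl (1.2 equiv; TMP = 2,2,6,6-tetramethylpiperidin-1-yl), THF, −40 °C, 8 added to the base; then cannulated into 9 (1.5 equiv), THF, −78 to −40 °C; aq. NH4Cl
Reagents that add atoms: none
Why: Proposed new method: the C6–H of the pyranone lies α to the ring oxygen at the β-terminus of the vinylogous ester and should be the most acidic ring C–H, so the hindered, non-nucleophilic magnesium amide is expected to remove it without conjugate addition, giving a σ-vinylmagnesium species that, unlike a C3 or C5 anion, cannot expel the ring oxygen and that adds 1,2 to one of the two equivalent squarate carbonyls; the closest known reactions are the TMP-zinc and TMP-magnesium amide metalation of chromones and 4-quinolones at C2, the C6 lithiation of uracils, and the 1,2-addition of aryl- and alkenyl-lithium or -magnesium reagents to dialkyl squarates, and the new carbinol stereocentre forms as a racemate that is erased in step 7.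

**Step 6**
Reactants: 11 racemic 4-{2-[3,5-bis(benzyloxy)-4-methoxyphenyl]-4-oxo-4H-pyran-6-yl}-4-hydroxy-2,3-dimethoxycyclobut-2-en-1-one
Product: 12 racemic 4-{2-[3,5-bis(benzyloxy)-4-methoxyphenyl]-4-oxo-4H-pyran-6-yl}-2,3,4-trimethoxycyclobut-2-en-1-one
Conditions: MeI (excess), Ag2O, 4 Å sieves, MeCN, rt, dark
Reagents that add atoms: iodomethane, CI
Why: Ag2O-promoted Williamson (Purdie) methylation etherifies the tertiary carbinol without a free alkoxide, so oxyanion-accelerated ring opening of the cyclobutenone is avoided, and iodomethane is too weak an alkylating agent to convert the pyranone carbonyl into a methoxypyrylium salt as methyl triflate would.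

**Step 7**
Reactants: 12 racemic 4-{2-[3,5-bis(benzyloxy)-4-methoxyphenyl]-4-oxo-4H-pyran-6-yl}-2,3,4-trimethoxycyclobut-2-en-1-one
Product: 15 3',5'-di-O-benzylgardenin E (2-[3,5-bis(benzyloxy)-4-methoxyphenyl]-5-hydroxy-6,7,8-trimethoxy-4H-chromen-4-one), via dienylketene 13 (not isolated), via 4a-H cyclohexadienone 14 (not isolated)
Conditions: p-xylene (degassed, 0.01 M), 138 °C, Ar
Reagents that add atoms: none
Why: Heating cleaves the C(=O)–C(OMe) bond of the cyclobutenone by conrotatory 4π ring opening to dienylketene 13, in which the former carbinol carbon carries the methoxy and the pyranonyl group. The ketene C=C, the central C=C and the pyranone C5=C6 bond then close ring A by thermal disrotatory 6π electrocyclization, forming the C4a–C5 bond and cyclohexadienone 14, whose doubly activated C4a–H tautomerizes to the aromatic, carbonyl-chelated 5-phenol. The closest known reaction type is the Moore thermal ring expansion of 4-aryl-, 4-heteroaryl- and 4-alkenyl-4-alkoxycyclobutenones to hydroquinone monoethers, and here the nucleophilic α-carbon C5 of the vinylogous ester is polarity-matched to the electrophilic ketene carbon. No stereocentre is created, since the racemic centre of 12 and the transient C4a centre of 14 both vanish on aromatization. The step needs inward rotation of the pyranonyl group, which the strong outward preference of the 4-methoxy donor secures, and ring opening is reversible, so a wrongly rotated ketene can return to 12. Regiochemistry is fixed because C5 is the only pyranone carbon that can reach the ketene carbon in a six-membered array and the methyl ether cannot lactonize onto the ketene; the ketone oxygen becomes 5-OH, the two vinyl methoxy groups become 6- and 7-OMe, and the carbinol methyl ether becomes 8-OMe.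

**Step 8**
Reactants: 15 3',5'-di-O-benzylgardenin E
Product: 16 gardenin E (5-hydroxy-2-(3,5-dihydroxy-4-methoxyphenyl)-6,7,8-trimethoxy-4H-chromen-4-one)
Conditions: H2 (1 atm), Pd/C (10%), EtOAc/MeOH, rt
Reagents that add atoms: none
Why: Heterogeneous hydrogenolysis cleaves the two benzylic C–O bonds to free the 3'- and 5'-phenols, while aryl methyl ethers, the chelated 5-OH and the vinylogous-ester C2=C3 bond of the flavone should be inert at 1 atm and room temperature.

**Compound list**

1 | methyl 3,5-dihydroxy-4-methoxybenzoate | COC(=O)c1cc(O)c(OC)c(O)c1 | starting material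
2 | methyl 3,5-bis(benzyloxy)-4-methoxybenzoate | COC(=O)c1cc(OCc2ccccc2)c(OC)c(OCc2ccccc2)c1 | intermediate
3 | 3,5-bis(benzyloxy)-4-methoxybenzoic acid | OC(=O)c1cc(OCc2ccccc2)c(OC)c(OCc2ccccc2)c1 | intermediate
4 | 3,5-bis(benzyloxy)-4-methoxybenzoyl chloride | ClC(=O)c1cc(OCc2ccccc2)c(OC)c(OCc2ccccc2)c1 | intermediate
5 | (E)-4-methoxybut-3-en-2-one | CO/C=C/C(C)=O | starting material
6 | lithium (E)-4-methoxybuta-1,3-dien-2-olate (kinetic enolate of 5) | [Li+].[O-]C(=C)/C=C/OC | intermediate
7 | (E)-1-[3,5-bis(benzyloxy)-4-methoxyphenyl]-5-methoxypent-4-ene-1,3-dione | CO/C=C/C(=O)CC(=O)c1cc(OCc2ccccc2)c(OC)c(OCc2ccccc2)c1 | intermediate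
8 | 2-[3,5-bis(benzyloxy)-4-methoxyphenyl]-4H-pyran-4-one | O=c1cc(-c2cc(OCc3ccccc3)c(OC)c(OCc3ccccc3)c2)occ1 | intermediate
9 | dimethyl squarate | COC1=C(OC)C(=O)C1=O | starting material
10 | {2-[3,5-bis(benzyloxy)-4-methoxyphenyl]-4-oxo-4H-pyran-6-yl}magnesium chloride (LiCl complex) | Cl[Mg]c1cc(=O)cc(-c2cc(OCc3ccccc3)c(OC)c(OCc3ccccc3)c2)o1 | intermediate
11 | racemic 4-{2-[3,5-bis(benzyloxy)-4-methoxyphenyl]-4-oxo-4H-pyran-6-yl}-4-hydroxy-2,3-dimethoxycyclobut-2-en-1-one | O=C1C(OC)=C(OC)C1(O)c1cc(=O)cc(-c2cc(OCc3ccccc3)c(OC)c(OCc3ccccc3)c2)o1 | intermediate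
12 | racemic 4-{2-[3,5-bis(benzyloxy)-4-methoxyphenyl]-4-oxo-4H-pyran-6-yl}-2,3,4-trimethoxycyclobut-2-en-1-one | O=C1C(OC)=C(OC)C1(OC)c1cc(=O)cc(-c2cc(OCc3ccccc3)c(OC)c(OCc3ccccc3)c2)o1 | intermediate
13 | dienylketene: 2,3,4-trimethoxy-4-{2-[3,5-bis(benzyloxy)-4-methoxyphenyl]-4-oxo-4H-pyran-6-yl}buta-1,3-dien-1-one, pyranonyl group cis to the ketene-bearing carbon | O=C=C(OC)/C(OC)=C(/OC)c1cc(=O)cc(-c2cc(OCc3ccccc3)c(OC)c(OCc3ccccc3)c2)o1 | intermediate
14 | racemic 2-[3,5-bis(benzyloxy)-4-methoxyphenyl]-6,7,8-trimethoxy-4aH-chromene-4,5-dione (keto tautomer of 15) | O=C1C(OC)=C(OC)C(OC)=C2OC(-c3cc(OCc4ccccc4)c(OC)c(OCc4ccccc4)c3)=CC(=O)C12 | intermediate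
15 | 3',5'-di-O-benzylgardenin E | COc1c(OCc2ccccc2)cc(-c2cc(=O)c3c(O)c(OC)c(OC)c(OC)c3o2)cc1OCc1ccccc1 | intermediate
16 | gardenin E | COc1c(O)cc(-c2cc(=O)c3c(O)c(OC)c(OC)c(OC)c3o2)cc1O | target

**Step count and risks**

Total step count: 8. Longest linear sequence: 8 steps (1 to 16); 5 and 9 are purchased partners.

Steps most likely to fail:

1. Step 5 (carries the new-method label). Deprotonation may go astray: carbonyl-directed metalation at C3 or C5 followed by ring opening through loss of the ring oxygen, conjugate addition of the metalated pyranone to unmetalated 8, or sluggish addition of the stabilized magnesium species to 9. Fallback by known chemistry, setting out from 9 and 4 and returning at 12: the pyranone ring is built after the bond to the squarate carbon has been made with an acetylide. The lithium acetylide of commercial tert-butyldimethyl(but-3-yn-2-yloxy)silane (n-BuLi, THF, −78 °C) is added to 9 and the lithium alkoxide is trapped with MeOTf to give 4-[3-(tert-butyldimethylsilyloxy)but-1-yn-1-yl]-2,3,4-trimethoxycyclobut-2-en-1-one F1 (diastereomer mixture, of no consequence). HF·pyridine releases 4-(3-hydroxybut-1-yn-1-yl)-2,3,4-trimethoxycyclobut-2-en-1-one F2, and Dess–Martin periodinane oxidizes it to 2,3,4-trimethoxy-4-(3-oxobut-1-yn-1-yl)cyclobut-2-en-1-one F3. Its lithium enolate (LiN(SiMe3)2, 2 equiv, THF, −78 °C) is C-acylated by 4 to give 4-{5-[3,5-bis(benzyloxy)-4-methoxyphenyl]-3,5-dioxopent-1-yn-1-yl}-2,3,4-trimethoxycyclobut-2-en-1-one F4. Base-catalysed 6-endo-dig addition of the diketone enol oxygen to the ynone (Et3N cat., CH2Cl2, rt) closes the pyranone and should give 12 directly, so steps 4 to 6 are bypassed and the route resumes at step 7. All operations stay at or below room temperature because 4-alkynylcyclobutenones ring-open on heating.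

2. Step 7 (key step). The dienylketene may fail to close onto C5 because the pyranone C5=C6 bond is a less willing 2π partner than a simple alkene or arene, so ketene oligomerization or decomposition at the required temperature could win. Fallback, setting out from 4 and returning at 16: ring C is built on a preformed ring A by Baker–Venkataraman chemistry. Commercial 1-(6-hydroxy-2,3,4,5-tetramethoxyphenyl)ethanone is O-acylated with 4 (pyridine, DMAP) to give 2-acetyl-3,4,5,6-tetramethoxyphenyl 3,5-bis(benzyloxy)-4-methoxybenzoate F5. KOH in pyridine (50 °C) moves the aroyl group to carbon, giving 1-[3,5-bis(benzyloxy)-4-methoxyphenyl]-3-(2-hydroxy-3,4,5,6-tetramethoxyphenyl)propane-1,3-dione F6. AcOH with catalytic H2SO4 cyclodehydrates it to 2-[3,5-bis(benzyloxy)-4-methoxyphenyl]-5,6,7,8-tetramethoxy-4H-chromen-4-one F7. BCl3 with pentamethylbenzene (CH2Cl2, −78 to 0 °C) should then remove both benzyl groups and the carbonyl-chelated 5-methyl group in one operation to give 16.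

3. Step 6. Etherification of the hindered tertiary α-ketol may stall, or the cyclobutenone may ring-open on the basic Ag2O surface. Fallback, setting out from 11 and returning at 15: the methyl group is introduced after the annulation. Carbinol 11 is thermolysed as such (degassed p-xylene, 138 °C, Ar), and the same electrocyclic cascade should give the hydroquinone 2-[3,5-bis(benzyloxy)-4-methoxyphenyl]-5,8-dihydroxy-6,7-dimethoxy-4H-chromen-4-one F8. Without exposure to air, F8 is treated with MeI (1.1 equiv) and K2CO3 in acetone. Only the free 8-OH should react, since the 5-OH is held in a hydrogen bond to the C4 carbonyl, and this gives 15.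

**Further compounds**

F1 | step 5 | 4-[3-(tert-butyldimethylsilyloxy)but-1-yn-1-yl]-2,3,4-trimethoxycyclobut-2-en-1-one | COC1=C(OC)C(OC)(C#CC(C)O[Si](C)(C)C(C)(C)C)C1=O
F2 | step 5 | 4-(3-hydroxybut-1-yn-1-yl)-2,3,4-trimethoxycyclobut-2-en-1-one | COC1=C(OC)C(OC)(C#CC(C)O)C1=O
F3 | step 5 | 2,3,4-trimethoxy-4-(3-oxobut-1-yn-1-yl)cyclobut-2-en-1-one | COC1=C(OC)C(OC)(C#CC(C)=O)C1=O
F4 | step 5 | 4-{5-[3,5-bis(benzyloxy)-4-methoxyphenyl]-3,5-dioxopent-1-yn-1-yl}-2,3,4-trimethoxycyclobut-2-en-1-one | COC1=C(OC)C(OC)(C#CC(=O)CC(=O)c2cc(OCc3ccccc3)c(OC)c(OCc3ccccc3)c2)C1=O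
F5 | step 7 | 2-acetyl-3,4,5,6-tetramethoxyphenyl 3,5-bis(benzyloxy)-4-methoxybenzoate | CC(=O)c1c(OC)c(OC)c(OC)c(OC)c1OC(=O)c1cc(OCc2ccccc2)c(OC)c(OCc2ccccc2)c1
F6 | step 7 | 1-[3,5-bis(benzyloxy)-4-methoxyphenyl]-3-(2-hydroxy-3,4,5,6-tetramethoxyphenyl)propane-1,3-dione | O=C(CC(=O)c1c(O)c(OC)c(OC)c(OC)c1OC)c1cc(OCc2ccccc2)c(OC)c(OCc2ccccc2)c1
F7 | step 7 | 2-[3,5-bis(benzyloxy)-4-methoxyphenyl]-5,6,7,8-tetramethoxy-4H-chromen-4-one | O=c1cc(-c3cc(OCc4ccccc4)c(OC)c(OCc4ccccc4)c3)oc2c(OC)c(OC)c(OC)c(OC)c12
F8 | step 6 | 2-[3,5-bis(benzyloxy)-4-methoxyphenyl]-5,8-dihydroxy-6,7-dimethoxy-4H-chromen-4-one | COc1c(OCc2ccccc2)cc(-c2cc(=O)c3c(O)c(OC)c(OC)c(O)c3o2)cc1OCc1ccccc1
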